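**Strategy**

The cyclohexa-2,5-diene ring (C1 = CHOAc, C2 = C–OMe, C4 = CHOH, C6 = carbon bearing the side chain) is cut at C3–C4 and C1–C6 into two three-carbon pieces. C4–C5–C6 with the acetylated side chain is an ynal, a 1,3-dielectrophile. C1–C2–C3 is 2-methoxyallyl acetate: its enol ether, which in the target lies between the two carbinol carbons, reacts twice as a nucleophile. In one flask a titanium-catalysed asymmetric carbonyl-ene reaction joins C3 to C4 and a gold-catalysed 6-endo-dig cycloisomerisation joins C1 to C6, a formal [3+3] annulation that gives the target itself. The side-chain stereocenter is bought with (R)-epichlorohydrin, C4 is set by the catalyst, and C1 is relayed from C4.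

Key step: step 8

Assumption: the (R)-binaphthyl ligand is taken to send the ene component to the Re face of the aldehyde; if the sense of induction is the opposite, the (S)-ligand is used. The non-isolated ene adduct is drawn as its (Z)-enol ether.

**Route**

Step 1
Reactants: 1 (R)-epichlorohydrin; 2 decylmagnesium bromide
Product: 3 (R)-1-chlorotridecan-2-ol
Conditions: CuI (10 mol%), THF, −40 to 0 °C; H2O quench
Reagents that add atoms: none
Why: Copper-catalysed Grignard opening of the epoxide at its CH2 carbon (SN2) should leave the stereocenter untouched and keep the chloride for the next ring closure.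

Step 2
Reactants: 3 (R)-1-chlorotridecan-2-ol
Product: 4 (R)-2-undecyloxirane
Conditions: NaOH, H2O/Et2O, rt
Reagents that add atoms: none
Why: Intramolecular Williamson etherification closes the epoxide at the CH2Cl carbon, so the carbinol center keeps its (R) configuration.

Step 3
Reactants: 4 (R)-2-undecyloxirane; 5 3,3-diethoxyprop-1-yne
Product: 7 (R)-1,1-diethoxyhexadec-2-yn-5-ol, via lithium acetylide 6 (not isolated)
Conditions: 5, n-BuLi, THF, −78 °C; BF3·OEt2; then 4, −78 °C
Reagents that add atoms: none
Why: BF3-promoted alkynylation of a terminal epoxide by the lithium acetylide should occur at the CH2 carbon and leave the carbinol stereocenter as bought.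

Step 4
Reactants: 7 (R)-1,1-diethoxyhexadec-2-yn-5-ol
Product: 8 (R)-1,1-diethoxyhexadec-2-yn-5-yl acetate
Conditions: Ac2O, pyridine, DMAP (cat.), CH2Cl2, 0 °C to rt
Reagents that add atoms: acetic anhydride, CC(=O)OC(C)=O
Why: DMAP-catalysed acylation installs the side-chain acetate of the target, which also keeps this oxygen from adding to the alkyne in the gold step.

Step 5
Reactants: 8 (R)-1,1-diethoxyhexadec-2-yn-5-yl acetate
Product: 9 (R)-1-oxohexadec-2-yn-5-yl acetate
Conditions: HCO2H/H2O (9:1), CH2Cl2, 0 °C to rt
Reagents that add atoms: water, O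
Why: Acid-catalysed acetal hydrolysis should release the ynal while the acetate survives aqueous formic acid.

Step 6
Reactants: 10 methyl 2-methoxyacrylate
Product: 11 2-methoxyprop-2-en-1-ol
Conditions: DIBAL-H (iBu2AlH, 2.2 equiv), Et2O, −78 to 0 °C; aq KNaC4H4O6 (sodium potassium tartrate)
Reagents that add atoms: none
Why: DIBAL-H 1,2-reduction of the ester gives the allylic alcohol, and the non-acidic tartrate work-up spares the enol ether.

Step 7
Reactants: 11 2-methoxyprop-2-en-1-ol
Product: 12 2-methoxyallyl acetate
Conditions: Ac2O, Et3N, DMAP (cat.), CH2Cl2, 0 °C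
Reagents that add atoms: acetic anhydride, CC(=O)OC(C)=O
Why: Acylation under basic conditions should leave the acid-labile enol ether intact.

Step 8
Reactants: 9 (R)-1-oxohexadec-2-yn-5-yl acetate; 12 2-methoxyallyl acetate
Product: 14 (1S,4S)-6-[(2R)-2-acetoxytridecyl]-4-hydroxy-2-methoxycyclohexa-2,5-dien-1-yl acetate (target), via ene adduct 13 (not isolated)
Conditions: 12 (3 equiv), Ti(OiPr)4/(R)-2-[(3-bromo-5-tert-butyl-2-hydroxybenzylidene)amino]-2'-hydroxy-1,1'-binaphthyl/3,5-di-tert-butylsalicylic acid (10 mol%), 2,6-di-tert-butyl-4-methylpyridine, toluene, 0 °C; then [(tBu2(2-biphenylyl)P)Au(MeCN)]SbF6 (5 mol%), CH2Cl2, −20 °C to rt; Et3N-deactivated silica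
Reagents that add atoms: none
Why: Proposed new method: the titanium Lewis acid mediates a carbonyl-ene reaction in which the CH2= carbon of 12 (future C3) adds to the aldehyde carbon of 9 (future C4) and a hydrogen of the CH2OAc group moves to oxygen, so that the enol ether now ends at the acetoxy carbon (13); cationic gold then activates the alkyne, this enol ether carbon (future C1) attacks the distal alkyne carbon (future C6) anti to gold, the C2 oxocarbenium ion loses a C3 proton to the hindered pyridine and the vinylgold is protonated at C5. The closest known reactions are the titanium–binaphthyl Schiff base catalysed ene reaction of 2-methoxypropene with aldehydes (ynals included) and gold-catalysed 6-endo-dig carbocyclisations of enol ethers and of 1,5-enynes to cyclohexa-1,4-dienes; their union in one flask, with a methyl enol ether that is regenerated, is new. The ring closes 6-endo-dig at the alkyne (6-endo-trig at the enol ether). C4 is set by the catalyst, which shields one face of the bound aldehyde so that C3 adds to the Re face; C1 is set by substrate control, a half-chair transition state that places the propargylic hydroxyl and the acetoxy group of the (Z)-enol ether both pseudoequatorial, which is the 1,4-trans ring. The step needs 6-endo over 5-exo closure, secured by the methoxy-stabilised cation at C2 and by the C4 oxygen, which makes C6 the more electrophilic alkyne carbon, and it needs loss of a C3 and not the C1 proton, favoured kinetically at the less hindered methylene as in amine-mediated ketal-to-enol-ether eliminations. The ynal and the enol ether cannot react with themselves, the acetylated side chain cannot add its oxygen to the alkyne, and the hindered base keeps the acid-labile product from ionising at C4.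

**Compound list**

1 | (R)-epichlorohydrin [(R)-2-(chloromethyl)oxirane] | ClC[C@H]1CO1 | starting material
2 | decylmagnesium bromide | CCCCCCCCCC[Mg]Br | starting material
3 | (R)-1-chlorotridecan-2-ol | CCCCCCCCCCC[C@@H](O)CCl | intermediate
4 | (R)-2-undecyloxirane | CCCCCCCCCCC[C@@H]1CO1 | intermediate
5 | 3,3-diethoxyprop-1-yne | C#CC(OCC)OCC | starting material
6 | lithium 3,3-diethoxyprop-1-yn-1-ide (not isolated) | [Li]C#CC(OCC)OCC | intermediate
7 | (R)-1,1-diethoxyhexadec-2-yn-5-ol | CCCCCCCCCCC[C@H](CC#CC(OCC)OCC)O | intermediate
8 | (R)-1,1-diethoxyhexadec-2-yn-5-yl acetate | CCCCCCCCCCC[C@H](CC#CC(OCC)OCC)OC(C)=O | intermediate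
9 | (R)-1-oxohexadec-2-yn-5-yl acetate | CCCCCCCCCCC[C@H](CC#CC=O)OC(C)=O | intermediate
10 | methyl 2-methoxyacrylate | C=C(OC)C(=O)OC | starting material
11 | 2-methoxyprop-2-en-1-ol | C=C(OC)CO | intermediate
12 | 2-methoxyallyl acetate | C=C(OC)COC(C)=O | intermediate
13 | (1Z,4R,8R)-4-hydroxy-2-methoxynonadec-1-en-5-yne-1,8-diyl diacetate (ene adduct, not isolated) | CCCCCCCCCCC[C@H](CC#C[C@H](O)C/C(OC)=C/OC(C)=O)OC(C)=O | intermediate
14 | (1S,4S)-6-[(2R)-2-acetoxytridecyl]-4-hydroxy-2-methoxycyclohexa-2,5-dien-1-yl acetate | CCCCCCCCCCC[C@H](CC1=C[C@H](O)C=C(OC)[C@H]1OC(C)=O)OC(C)=O | target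

**Step count**

Total steps: 8. Longest linear sequence: 6 steps (1, 2, 3, 4, 5, 8).

**Steps most likely to fail**

1. Step 8 (Proposed new method). What may go wrong: poor facial control when C1 adds to C6, which would give the 1,4-cis ring; closure to the five-membered ring at the inner alkyne carbon; or loss of the C1 proton in place of a C3 proton, after which water is lost and the ring aromatises. The fallback uses known chemistry, sets out from 9 (with 11 as the second piece) and returns at 14. Hydroiodination of 9 (NaI, AcOH) should give the (Z)-β-iodoenal F1. Enantioselective vinylation of its aldehyde (divinylzinc, Zn(CH=CH2)2, catalytic chiral amino alcohol) and silylation (TESCl, imidazole) should give the vinyl iodide F2. Oxidation of 11 with MnO2 should give 2-methoxyacrolein F3. A Nozaki–Hiyama–Kishi coupling of F2 with F3 (CrCl2, NiCl2 cat., chiral sulfonamide ligand, DMSO) and acetylation (Ac2O, DMAP) should give the triene acetate F4, so that both ring carbinols are set by reagent control before the ring exists. Ring-closing metathesis of the vinyl group onto the methyl enol ether (second-generation Grubbs catalyst, toluene, 60 °C) should give the triethylsilyl ether F5, and buffered fluoride (TBAF, AcOH, THF) should release 14.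

2. Step 5. What may go wrong: decomposition of the ynal during acetal hydrolysis, by elimination of the homopropargylic acetate or by oligomerisation. The fallback sets out from 4 and returns at 9. Opening of 4 with the lithium acetylide of tert-butyldimethyl(prop-2-yn-1-yloxy)silane (n-BuLi, BF3·OEt2, THF, −78 °C) should give the alcohol F6. Acetylation should give its acetate F7, and desilylation (HF·pyridine, THF) the propargylic alcohol F8. Oxidation with MnO2 in CH2Cl2 should then give 9 under neutral conditions.

3. Step 3. What may go wrong: ionisation of the acetal by BF3 or incomplete opening of the epoxide. The fallback sets out from 4 and returns at 7. Opening of 4 with lithium acetylide–ethylenediamine complex (LiC≡CH·H2NCH2CH2NH2, DMSO, rt) should give the terminal alkyne F9. Its bis-magnesium salt (EtMgBr, 2 equiv, THF) is then heated with triethyl orthoformate (Bodroux–Chichibabin-type acetal synthesis) to give 7, with no Lewis acid present beside the acetal.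

**Further compounds**

F1 | step 8 | (2Z,5R)-3-iodo-1-oxohexadec-2-en-5-yl acetate | CCCCCCCCCCC[C@H](C/C(I)=C/C=O)OC(C)=O
F2 | step 8 | (3R,4Z,7R)-5-iodo-3-[(triethylsilyl)oxy]octadeca-1,4-dien-7-yl acetate | CCCCCCCCCCC[C@H](C/C(I)=C/[C@H](O[Si](CC)(CC)CC)C=C)OC(C)=O
F3 | step 8 | 2-methoxyacrolein | C=C(OC)C=O
F4 | step 8 | (3S,4Z,6R)-4-[(2R)-2-acetoxytridecyl]-2-methoxy-6-[(triethylsilyl)oxy]octa-1,4,7-trien-3-yl acetate | CCCCCCCCCCC[C@H](C/C(=C/[C@H](O[Si](CC)(CC)CC)C=C)[C@H](OC(C)=O)C(OC)=C)OC(C)=O
F5 | step 8 | (1S,4S)-6-[(2R)-2-acetoxytridecyl]-2-methoxy-4-[(triethylsilyl)oxy]cyclohexa-2,5-dien-1-yl acetate | CCCCCCCCCCC[C@H](CC1=C[C@H](O[Si](CC)(CC)CC)C=C(OC)[C@H]1OC(C)=O)OC(C)=O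
F6 | step 5 | (R)-1-[(tert-butyldimethylsilyl)oxy]hexadec-2-yn-5-ol | CCCCCCCCCCC[C@H](CC#CCO[Si](C)(C)C(C)(C)C)O
F7 | step 5 | (R)-1-[(tert-butyldimethylsilyl)oxy]hexadec-2-yn-5-yl acetate | CCCCCCCCCCC[C@H](CC#CCO[Si](C)(C)C(C)(C)C)OC(C)=O
F8 | step 5 | (R)-1-hydroxyhexadec-2-yn-5-yl acetate | CCCCCCCCCCC[C@H](CC#CCO)OC(C)=O
F9 | step 3 | (R)-pentadec-1-yn-4-ol | CCCCCCCCCCC[C@H](CC#C)O
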